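| flask | L | Z | temperature | remark | time |
|---|---|---|---|---|---|
| grey | 0.12 M | 0.18 M | 105 °C | run made earlier |  |
| red | 0.12 M | 0.25 M | 116 °C | run made earlier |  |
| blue | 0.12 M | 0.40 M | 105 °C | run made earlier |  |
| winter | 0.12 M | 0.180 M (in portions, 5, over 1.0 min) | 110 °C | first portion at the start, last at 1.0 min | 2.5 min |
| summer | 0.12 M (fed, over 1.0 min) | 0.180 M |  | the addition at 80 °C, then warmed to 110 °C; the feed brings no volume worth counting | 2.5 min |
| autumn | 0.12 M (fed, over 1.0 min) | 0.180 M | 110 °C | all else is in the flask from the start; the feed brings no volume worth counting | 2.5 min |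
| spring | 0.12 M | 0.180 M |  | everything together at the start at 80 °C, warmed to 110 °C at 1.0 min | 2.5 min |
| dusk | 0.12 M | 0.180 M | 110 °C | everything together at the start | 2.5 min |

| run | time / min | G / % |
|---|---|---|
| grey | 0.167 | 25.0 |
| grey | 0.417 | 22.9 |
| grey | 0.667 | 22.3 |
| grey | 1.00 | 23.2 |
| grey | 1.50 | 23.5 |
| grey | 2.00 | 21.4 |
| grey | 2.50 | 23.1 |
| red | 0.250 | 14.5 |
| red | 0.333 | 12.1 |
| red | 0.500 | 11.3 |
| red | 0.833 | 13.2 |
| red | 1.33 | 13.7 |
| red | 2.00 | 11.5 |
| red | 3.00 | 12.6 |
| blue | 0.167 | 7.5 |
| blue | 0.500 | 2.8 |
| blue | 0.833 | 1.0 |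
| blue | 1.33 | 0 |
| blue | 2.00 | 0.3 |
| blue | 2.50 | 0 |
| blue | 3.00 | 0 |

(standard deviation of a reading: 1 percentage point)

- steps that have been proposed: Z + D -> J; G <-> E; Z + G -> D; L + Z -> G

- the flask that comes out highest in amount of G, in percent of the L charged, or "all alike" when all lie within 1.5 percentage points (winter / summer / autumn / spring / dusk / all alike)
- G at the end, in percent of the L charged, winter
- G at the end, in percent of the L charged, summer
- G at the end, in percent of the L charged, autumn
- G at the end, in percent of the L charged, spring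
- G at the end, in percent of the L charged, dusk

1. At the last reading the grey run shows G at 23.1% and the blue run shows 0%. Both started with L at 0.12 M, but grey had Z at 0.18 M and blue at 0.40 M.

2. A bench rule of thumb says that one Z turns one L into G, so a charge above one Z per L should carry G close to 100 percent of the L. Grey has 1.50 Z per L, yet it reads 23.1%, so the rule fails in grey. The proposed steps show a way past it: Z + G -> D and Z + D -> J, so one L can take up 3 Z on its way to J.

3. Z charged over 3 times the L charged comes to 0.500 in the new flasks, and this ratio is the coverage. The border lies at one. Blue stands above it at 1.11, and its G fades to 0%. Grey stands below it at 0.500, and its G stays near 23.1%.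

4. My own reckoning goes no further than this. With coverage below one, Z is the limiting reagent, so I expect each new flask to stop taking up Z when its 0.180 M has reacted, at 1.50 Z taken up per L charged. Coverage gives the new flasks one figure, so it does not rank them.

5. The forecast does rank them. It picks spring at 32% (range 24% to 38%), with summer 26%, winter 21%, dusk 21% and autumn 15%. Its ground for the pick is in its own words: “Spring does most of its conversion at 80 °C”.

6. Spring comes out highest at 28.6%, against winter 22.7%, summer 21.4%, dusk 21.9% and autumn 11.8%. Left ten times as long, spring still gives 28.6%. In spring Z stands at 0% of its own charge, and G plus E, plus 2 times D, plus 3 times J comes to 1.50 Z per L charged, which is 3 times the coverage.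

    Z + D → J (k = 1.29 M⁻¹ s⁻¹, Ea = 46.0 kJ mol⁻¹)
    G ⇌ E (K = 0.350, k = 0.127 s⁻¹, Ea = 88.0 kJ mol⁻¹, ΔH = −27.0 kJ mol⁻¹)
    Z + G → D (k = 2.83 M⁻¹ s⁻¹, Ea = 66.0 kJ mol⁻¹)
    L + Z → G (k = 2.06 M⁻¹ s⁻¹, Ea = 45.0 kJ mol⁻¹)
    (constants at 110 °C)

7. The neighbour of autumn with Z at 0.72 M has coverage 2.00, so L can go through to J with 50.0% of the Z left over. The computed flask ends with J at 100%, G at 0% and Z at 50.0% of its own charge.

All runs are calculated with constants of no real substance, noise included.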